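Everything rests on cutting both isoquinoline–naphthalene bonds, C5–C8' and C5–C1''. In each tetrahydroisoquinoline the benzenoid ring carries the biaryl carbon C5 para to the C8 hydroxyl. This ring can therefore enter as a 5,8-quinone whose C8 carbonyl is masked as a dimethyl ketal, with C1 and C3 (both R) already installed. In one operation a 6',6''-binaphthalene brominated at C8' and C1'' (both naphthols as MOM ethers) is metallated twice and adds to the free C5 carbonyl of two monoketal molecules. Ketal hydrolysis with zinc reduction re-aromatizes both rings, and a single acid treatment removes all protecting groups.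

Key step: step 18

Locants: isoquinoline atoms are C1–C8a. Naphthalene half A is primed (2'-Me, 4'-OMe, 5'-O, 6' link, 8' isoquinoline). Half B is double-primed (1'' isoquinoline, 2''-Me, 4''-OMe, 5''-O, 6'' link).

Assumption: the drawn structure fixes only C1 and C3 of both isoquinolines (all four R, each ring 1,3-trans) and leaves the biaryl axes open. No axial control is claimed. The rotationally hindered C5–C1'' axis should give two atropisomers of 32 and 33, to be separated by HPLC.

**Binaphthalene branch**

Step 1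
Reactants: 1 3-methylbut-2-enoyl chloride
Product: 2 N,N-diethyl-3-methylbut-2-enamide
Conditions: Et2NH, aq NaOH, CH2Cl2, 0 °C to rt
Reagents that add atoms: diethylamine, CCNCC
Why: Schotten–Baumann acylation of a secondary amine by an acid chloride; a double-bond isomer, should one form, is harmless because it gives the same dienolate in step 3.

Step 2
Reactants: 3 3-bromophenol
Product: 4 1-bromo-3-(methoxymethoxy)benzene
Conditions: NaH, MOMCl, THF, 0 °C to rt
Reagents that add atoms: chloromethyl methyl ether, COCCl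
Why: Williamson-type O-alkylation of a sodium phenolate; the MOM group later acidifies C2–H for aryne formation and directs the metalation of step 5.

Step 3
Reactants: 2 N,N-diethyl-3-methylbut-2-enamide; 4 1-bromo-3-(methoxymethoxy)benzene
Product: 7 8-(methoxymethoxy)-3-methylnaphthalen-1-ol, via lithium dienolate 5 (not isolated), via aryne 6 (not isolated)
Conditions: LDA (excess), THF, −78 °C, 2; then 4, −78 °C to rt; H2O
Reagents that add atoms: none
Why: Known aryne annulation with a senecioamide dienolate: the γ-carbon attacks the aryne carbon remote from OMOM (inductive control), the aryl anion formed next to OMOM acylates on the amide with loss of LiNEt2, and tautomerization gives the naphthol with OH peri to OMOM and the methyl meta to OH.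

Step 4
Reactants: 7 8-(methoxymethoxy)-3-methylnaphthalen-1-ol
Product: 8 1-methoxy-8-(methoxymethoxy)-3-methylnaphthalene
Conditions: MeI, K2CO3, DMF, rt
Reagents that add atoms: iodomethane, CI
Why: Williamson ether synthesis on the only free hydroxyl, which fixes the 4'-OMe/5'-OMOM/2'-Me pattern of both naphthalene halves.

Step 5
Reactants: 8 1-methoxy-8-(methoxymethoxy)-3-methylnaphthalene (two molecules)
Product: 10 symmetric 6',6''-binaphthalene bis-MOM ether (8,8'-dimethoxy-1,1'-bis(methoxymethoxy)-6,6'-dimethyl-2,2'-binaphthalene), via aryllithium 9 (not isolated)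
Conditions: n-BuLi, TMEDA, Et2O, 0 °C to rt; then anhydrous CuCl2, −78 °C to rt
Reagents that add atoms: none
Why: Directed ortho-metalation by OMOM (its peri position is occupied by OMe, so only the C–H of the future C6' is within reach), followed by the known oxidative homocoupling of an aryllithium with CuCl2.

Step 6
Reactants: 10 symmetric binaphthalene bis-MOM ether
Product: 11 symmetric binaphthol (8,8'-dimethoxy-6,6'-dimethyl-2,2'-binaphthalene-1,1'-diol)
Conditions: conc. HCl (cat.), MeOH–THF, 50 °C, argon
Reagents that add atoms: none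
Why: Acid-catalysed acetal exchange removes both MOM groups as dimethoxymethane, while the aryl methyl ethers are inert.

Step 7
Reactants: 11 symmetric binaphthol
Product: 12 binaphthol monoacetate (5''-OAc in half B; 5'-OH free in half A)
Conditions: Ac2O (1 equiv, slow addition), Et3N, DMAP (cat.), CH2Cl2, −20 °C
Reagents that add atoms: acetic anhydride, CC(=O)OC(C)=O
Why: DMAP-catalysed acyl transfer; as with other 2,2'-biaryl diols the first ester shields the neighbouring hydroxyl, so one equivalent should stop largely at the monoester, and recovered 11 or diacetate (returned to 11 under the conditions of step 9) is recycled.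

Step 8
Reactants: 12 binaphthol monoacetate
Product: 13 dibromo monoacetate (8'-Br and 5'-OH in half A; 1''-Br and 5''-OAc in half B)
Conditions: NBS (2 equiv, two portions), MeCN–CH2Cl2, dark, −20 °C then rt
Reagents that add atoms: N-bromosuccinimide, O=C1CCC(=O)N1Br
Why: Electrophilic aromatic bromination under electronic control: in half A the free 5'-OH, whose ortho carbon holds the biaryl bond, directs to its para carbon C8', whereas in half B the acetate mutes O-5'' so that 4''-OMe directs to its para carbon C1'', which the 2''-methyl activates further.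

Step 9
Reactants: 13 dibromo monoacetate
Product: 14 8',1''-dibromo binaphthol
Conditions: K2CO3, MeOH–THF, rt, argon
Reagents that add atoms: none
Why: Base-catalysed transesterification of an aryl acetate with methanol; the aryl bromides and methyl ethers are untouched.

Step 10
Reactants: 14 8',1''-dibromo binaphthol
Product: 15 8',1''-dibromo binaphthalene bis(methoxymethyl) ether
Conditions: NaH, MOMCl, THF–DMF, 0 °C to rt
Reagents that add atoms: chloromethyl methyl ether, COCCl
Why: Williamson-type alkylation of both hindered, hydrogen-bonded naphthols as their sodium salts; MOM resists t-BuLi and falls in the same acid step as Boc at the end.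

**Isoquinoline branch**

Step 11
Reactants: 16 2-bromo-4-methoxyphenol
Product: 17 1-(benzyloxy)-2-bromo-4-methoxybenzene
Conditions: BnBr, K2CO3, DMF, rt
Reagents that add atoms: benzyl bromide, BrCc1ccccc1
Why: Williamson ether synthesis; the benzyl group marks the oxygen that becomes the C5 carbonyl and keeps it distinct from the methyl ether at the future C8.

Step 12
Reactants: 17 1-(benzyloxy)-2-bromo-4-methoxybenzene; 18 tert-butyl (2R)-2-methylaziridine-1-carboxylate
Product: 20 tert-butyl N-[(2R)-1-(2-benzyloxy-5-methoxyphenyl)propan-2-yl]carbamate, via Grignard reagent 19 (not isolated)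
Conditions: Mg, THF, 40 °C; then CuBr·SMe2 (cat.), 18, −30 °C to rt; H2O
Reagents that add atoms: none
Why: Copper-catalysed SN2 opening of a carbamate-activated aziridine by an aryl Grignard reagent at the unsubstituted CH2; the stereocentre is not involved, so the R configuration of 18 becomes C3 (R).

Step 13
Reactants: 20 tert-butyl N-[(2R)-1-(2-benzyloxy-5-methoxyphenyl)propan-2-yl]carbamate
Product: 22 N-[(2R)-1-(2-benzyloxy-5-methoxyphenyl)propan-2-yl]acetamide, via primary amine 21 (not isolated)
Conditions: HCl in dioxane, rt; evaporate; then Ac2O, Et3N, CH2Cl2, 0 °C to rt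
Reagents that add atoms: acetic anhydride, CC(=O)OC(C)=O
Why: Acidolysis of the Boc group followed by N-acetylation; the acetyl group supplies C1 and its methyl, and the benzyl aryl ether tolerates HCl in dioxane.

Step 14
Reactants: 22 N-[(2R)-1-(2-benzyloxy-5-methoxyphenyl)propan-2-yl]acetamide
Product: 23 (3R)-5-(benzyloxy)-8-methoxy-1,3-dimethyl-3,4-dihydroisoquinoline
Conditions: Tf2O, 2-chloropyridine, CH2Cl2, −78 °C to rt
Reagents that add atoms: none
Why: Bischler–Napieralski cyclodehydration under mild amide activation; the only free carbon ortho to the side chain is also ortho to OMe, so the closure is regiochemically unambiguous, and the low temperature protects C3.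

Step 15
Reactants: 23 (3R)-5-(benzyloxy)-8-methoxy-1,3-dimethyl-3,4-dihydroisoquinoline
Product: 24 (1R,3R)-5-(benzyloxy)-8-methoxy-1,3-dimethyl-1,2,3,4-tetrahydroisoquinoline (1,3-trans)
Conditions: AlMe3, LiAlH4, THF, −78 °C to 0 °C; H2O
Reagents that add atoms: none
Why: Established trans-selective hydride reduction of 1,3-dimethyl-3,4-dihydroisoquinolines: AlMe3 bound to nitrogen pushes the C3 methyl pseudoaxial, and pseudoaxial hydride delivery to C1 of that conformer sets C1 as R under control of C3 (borohydride alone would give the cis isomer).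

Step 16
Reactants: 24 (1R,3R)-5-(benzyloxy)-8-methoxy-1,3-dimethyl-1,2,3,4-tetrahydroisoquinoline
Product: 26 tert-butyl (1R,3R)-5-hydroxy-8-methoxy-1,3-dimethyl-3,4-dihydro-1H-isoquinoline-2-carboxylate, via N-Boc benzyl ether 25 (not isolated)
Conditions: Boc2O, MeOH, 40 °C; then Pd/C, H2 (1 atm), rt, same flask
Reagents that add atoms: di-tert-butyl dicarbonate, CC(C)(C)OC(=O)OC(=O)OC(C)(C)C
Why: Carbamate formation on the secondary amine followed by hydrogenolysis of the benzyl aryl ether; nitrogen must be acylated before the oxidation of step 17, and neither operation touches C1 or C3.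

Step 17
Reactants: 26 tert-butyl (1R,3R)-5-hydroxy-8-methoxy-1,3-dimethyl-3,4-dihydro-1H-isoquinoline-2-carboxylate
Product: 27 tert-butyl (1R,3R)-8,8-dimethoxy-1,3-dimethyl-5-oxo-1,3,4,8-tetrahydroisoquinoline-2(5H)-carboxylate (5,8-quinone 8-monoketal)
Conditions: PhI(OAc)2, MeOH, 0 °C; NaHCO3 work-up
Reagents that add atoms: methanol, CO
Why: Oxidative dearomatization of a para-methoxyphenol by hypervalent iodine in methanol; methanol is captured at the carbon that already bears OMe (C8), which leaves a single carbonyl at C5.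

**Union and endgame**

Step 18
Reactants: 15 8',1''-dibromo binaphthalene bis(methoxymethyl) ether; 27 quinone 8-monoketal (two molecules)
Product: 30 bis-carbinol adduct (both C5 carbinols as epimer mixtures), via dilithio binaphthalene 28 (not isolated), via bis(dichlorocerium) reagent 29 (not isolated)
Conditions: t-BuLi (4 equiv), THF, −78 °C; anhydrous CeCl3, THF, −78 °C; then 27 (2.4 equiv), −78 °C to −40 °C; H2O
Reagents that add atoms: none
Why: Bromine–lithium exchange with two equivalents of t-BuLi per bromine gives the 8',1''-dilithio species 28, and transmetalation to the less basic, more oxophilic organocerium 29 precedes attack on the only carbonyl (C5) of two molecules of 27, which forms C5–C8' and C5–C1'' as tertiary alkoxides. The closest known reaction type is the 1,2-addition of aryllithium or arylcerium reagents to 4,4-dimethoxycyclohexa-2,5-dienones, run here twice on one nucleophile. No ring is closed. The two new carbinol centres are not controlled and need not be, since both become sp2 carbons in step 19, while C1 and C3 are spectators brought in by 27. The step needs 1,2- over 1,4-addition and addition over removal of the vinylogously acidic C1–H: the hard carbon nucleophile at −78 °C secures the first, cerium the second, and the C8 ketal leaves no second carbonyl, so the attacked carbon is unambiguous. The crowded bond beside the 2''-methyl is thus made through an open carbonyl-addition transition state instead of a metal-centred reductive elimination.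

Step 19
Reactants: 30 bis-carbinol adduct
Product: 32 bis(N-Boc) bis(MOM) quateraryl bearing free C8 phenols, via bis-quinol 31 (not isolated)
Conditions: AcOH–THF–H2O, rt; then Zn dust, rt
Reagents that add atoms: water, O
Why: Mild acid hydrolysis of the doubly allylic ketals gives the para-quinols, and zinc then transfers two electrons to each dienone so that the C5 hydroxyl leaves as water and the ring becomes the C8 phenol (known reductive aromatization of para-quinols); hydrolysis must come first because reduction of the ketal itself would leave an 8-O-methyl ether, and MOM and Boc tolerate acetic acid.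

Step 20
Reactants: 32 bis(N-Boc) bis(MOM) quateraryl
Product: 33 target CNP0077060.1
Conditions: HCl in MeOH, argon, rt to 40 °C; then aq NaHCO3; HPLC
Reagents that add atoms: none
Why: Global acidolysis: both MOM acetals exchange into dimethoxymethane and both Boc groups fragment in one operation, methanol traps the cationic fragments, and the aryl methyl ethers and the four stereocentres are unaffected.

**Compound list**

1 | 3-methylbut-2-enoyl chloride | CC(C)=CC(=O)Cl | starting material
2 | N,N-diethyl-3-methylbut-2-enamide | CCN(CC)C(=O)C=C(C)C | intermediate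
3 | 3-bromophenol | Oc1cccc(Br)c1 | starting material
4 | 1-bromo-3-(methoxymethoxy)benzene | COCOc1cccc(Br)c1 | intermediate
5 | lithium 1-(diethylamino)-3-methylbuta-1,3-dien-1-olate (dienolate of 2) | C=C(C)C=C(O[Li])N(CC)CC | intermediate
6 | 3-(methoxymethoxy)benzyne | COCOC1=CC=CC#C1 | intermediate
7 | 8-(methoxymethoxy)-3-methylnaphthalen-1-ol | COCOc1cccc2cc(C)cc(O)c12 | intermediate
8 | 1-methoxy-8-(methoxymethoxy)-3-methylnaphthalene | COCOc1cccc2cc(C)cc(OC)c12 | intermediate
9 | 7-lithio-1-methoxy-8-(methoxymethoxy)-3-methylnaphthalene | COCOc1c([Li])ccc2cc(C)cc(OC)c12 | intermediate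
10 | 8,8'-dimethoxy-1,1'-bis(methoxymethoxy)-6,6'-dimethyl-2,2'-binaphthalene | COc1cc(C)cc2ccc(-c3ccc4cc(C)cc(OC)c4c3OCOC)c(OCOC)c12 | intermediate
11 | 8,8'-dimethoxy-6,6'-dimethyl-2,2'-binaphthalene-1,1'-diol | COc1cc(C)cc2ccc(-c3ccc4cc(C)cc(OC)c4c3O)c(O)c12 | intermediate
12 | monoacetate of 11 (5''-OAc, 5'-OH) | COc1cc(C)cc2ccc(-c3ccc4cc(C)cc(OC)c4c3OC(C)=O)c(O)c12 | intermediate
13 | 8',1''-dibromo monoacetate (Br para to free OH in half A, Br para to OMe in half B) | COc1cc(C)cc2c(Br)cc(-c3ccc4c(Br)c(C)cc(OC)c4c3OC(C)=O)c(O)c12 | intermediate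
14 | 8',1''-dibromo binaphthol | COc1cc(C)cc2c(Br)cc(-c3ccc4c(Br)c(C)cc(OC)c4c3O)c(O)c12 | intermediate
15 | 8',1''-dibromo binaphthalene bis(methoxymethyl) ether | COc1cc(C)cc2c(Br)cc(-c3ccc4c(Br)c(C)cc(OC)c4c3OCOC)c(OCOC)c12 | intermediate
16 | 2-bromo-4-methoxyphenol | COc1ccc(O)c(Br)c1 | starting material
17 | 1-(benzyloxy)-2-bromo-4-methoxybenzene | COc1ccc(OCc2ccccc2)c(Br)c1 | intermediate
18 | tert-butyl (2R)-2-methylaziridine-1-carboxylate | C[C@@H]1CN1C(=O)OC(C)(C)C | starting material
19 | [2-(benzyloxy)-5-methoxyphenyl]magnesium bromide | COc1ccc(OCc2ccccc2)c([Mg]Br)c1 | intermediate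
20 | tert-butyl N-[(2R)-1-(2-benzyloxy-5-methoxyphenyl)propan-2-yl]carbamate | C[C@@H](NC(=O)OC(C)(C)C)Cc1cc(OC)ccc1OCc1ccccc1 | intermediate
21 | (2R)-1-(2-benzyloxy-5-methoxyphenyl)propan-2-amine (present as hydrochloride) | C[C@@H](N)Cc1cc(OC)ccc1OCc1ccccc1 | intermediate
22 | N-[(2R)-1-(2-benzyloxy-5-methoxyphenyl)propan-2-yl]acetamide | C[C@@H](NC(C)=O)Cc1cc(OC)ccc1OCc1ccccc1 | intermediate
23 | (3R)-5-(benzyloxy)-8-methoxy-1,3-dimethyl-3,4-dihydroisoquinoline | C(c1ccccc1)Oc1ccc(OC)c2c1C[C@@H](C)N=C2C | intermediate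
24 | (1R,3R)-5-(benzyloxy)-8-methoxy-1,3-dimethyl-1,2,3,4-tetrahydroisoquinoline | C(c1ccccc1)Oc1ccc(OC)c2c1C[C@@H](C)N[C@@H]2C | intermediate
25 | tert-butyl (1R,3R)-5-(benzyloxy)-8-methoxy-1,3-dimethyl-3,4-dihydro-1H-isoquinoline-2-carboxylate | C(c1ccccc1)Oc1ccc(OC)c2c1C[C@@H](C)N(C(=O)OC(C)(C)C)[C@@H]2C | intermediate
26 | tert-butyl (1R,3R)-5-hydroxy-8-methoxy-1,3-dimethyl-3,4-dihydro-1H-isoquinoline-2-carboxylate | Oc1ccc(OC)c2c1C[C@@H](C)N(C(=O)OC(C)(C)C)[C@@H]2C | intermediate
27 | tert-butyl (1R,3R)-8,8-dimethoxy-1,3-dimethyl-5-oxo-1,3,4,8-tetrahydroisoquinoline-2(5H)-carboxylate | O=C1C=CC(OC)(OC)C2=C1C[C@@H](C)N(C(=O)OC(C)(C)C)[C@@H]2C | intermediate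
28 | 8',1''-dilithio binaphthalene bis-MOM ether | COc1cc(C)cc2c([Li])cc(-c3ccc4c([Li])c(C)cc(OC)c4c3OCOC)c(OCOC)c12 | intermediate
29 | 8',1''-bis(dichlorocerium) binaphthalene bis-MOM ether | COc1cc(C)cc2c([Ce](Cl)Cl)cc(-c3ccc4c([Ce](Cl)Cl)c(C)cc(OC)c4c3OCOC)c(OCOC)c12 | intermediate
30 | bis-carbinol adduct (C5 carbinols undefined; C1, C3 all R) | COc1cc(C)cc2c(C3(O)C=CC(OC)(OC)C4=C3C[C@@H](C)N(C(=O)OC(C)(C)C)[C@@H]4C)cc(-c3ccc4c(C5(O)C=CC(OC)(OC)C6=C5C[C@@H](C)N(C(=O)OC(C)(C)C)[C@@H]6C)c(C)cc(OC)c4c3OCOC)c(OCOC)c12 | intermediate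
31 | bis-quinol (5-aryl-5-hydroxy-8-oxo rings) | COc1cc(C)cc2c(C3(O)C=CC(=O)C4=C3C[C@@H](C)N(C(=O)OC(C)(C)C)[C@@H]4C)cc(-c3ccc4c(C5(O)C=CC(=O)C6=C5C[C@@H](C)N(C(=O)OC(C)(C)C)[C@@H]6C)c(C)cc(OC)c4c3OCOC)c(OCOC)c12 | intermediate
32 | bis(N-Boc) bis(MOM) quateraryl with free C8 phenols | COc1cc(C)cc2c(-c3ccc(O)c4c3C[C@@H](C)N(C(=O)OC(C)(C)C)[C@@H]4C)cc(-c3ccc4c(-c5ccc(O)c6c5C[C@@H](C)N(C(=O)OC(C)(C)C)[C@@H]6C)c(C)cc(OC)c4c3OCOC)c(OCOC)c12 | intermediate
33 | CNP0077060.1 | COc1cc(C)cc2c(-c3ccc(O)c4c3C[C@@H](C)N[C@@H]4C)cc(-c3ccc4c(-c5ccc(O)c6c5C[C@@H](C)N[C@@H]6C)c(C)cc(OC)c4c3O)c(O)c12 | target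

Total step count: 20.
Longest linear sequence: 12 steps (steps 2–10, then 18–20). The isoquinoline branch runs 10 steps to the target (steps 11–17, then 18–20).

**Steps most likely to fail**

1. Step 18.
- Risk: the hindered naphthyl metal at C1'' may act as a base towards C1–H of 27 or may not add at all. The second bond is then lost to protonation, and C1 is exposed to epimerization.
- Fallback: known cross-coupling chemistry that sets out from 26 and 15 and returns at 33.
- Phenol 26 is converted with Tf2O and pyridine into the 5-triflate F1.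
- BBr3 in CH2Cl2 cleaves the 8-O-methyl ether together with the Boc group to give the amino phenol triflate F2.
- Boc2O and NaHCO3 restore the carbamate in the N-Boc phenol F3, and MOMCl with iPr2NEt gives the 8-MOM ether F4.
- Miyaura borylation (B2pin2, PdCl2(dppf), KOAc, dioxane, 80 °C) gives the 5-pinacolboronate F5.
- Twofold Suzuki–Miyaura coupling of F5 with dibromide 15 (Pd(OAc)2, SPhos, K3PO4, toluene–H2O, 90 °C) keeps the hindered partner as the halide and gives the fully protected quateraryl F6.
- F6 under the conditions of step 20 gives 33.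

2. Step 19.
- Risk: in acid the tertiary, doubly allylic carbinols may ionize, or the quinols may undergo a 1,2-aryl shift before electron transfer. The reduction may also stop after one ring.
- Fallback: sets out from 31 and returns at 32.
- Compound 31 is isolated after the aqueous acetic acid stage and reduced at both carbonyls by Luche reduction (NaBH4, CeCl3·7H2O, MeOH, −78 °C) to the bis(cyclohexa-2,5-diene-1,4-diol) F7.
- Catalytic PPTS in CH2Cl2 then ionizes each C5 hydroxyl to an arenium ion, which loses the C8 proton. Dehydrative aromatization thus gives 32.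
- Hydride addition followed by loss of water replaces the dissolving-metal step.

3. Step 8.
- Risk: the second bromination may lose site selectivity, through further attack on or oxidation of the bromonaphthol half. The acetyl group may also migrate between the two neighbouring oxygens, which would redirect bromine to C8''.
- Fallback: sets out from 12 and returns at 15. The two brominations are separated by a protecting-group change, so that each one meets a single activated ring.
- One equivalent of NBS at −20 °C gives the 8'-bromo monoacetate F8.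
- MOMCl with iPr2NEt caps the naphthol as the 8'-bromo MOM ether acetate F9.
- A second equivalent of NBS at rt brominates only C1'' to give the dibromo MOM ether acetate F10.
- K2CO3 in MeOH gives the dibromo mono-MOM naphthol F11.
- NaH with MOMCl gives 15.

Further compounds
F1 | step 18 | tert-butyl (1R,3R)-8-methoxy-1,3-dimethyl-5-(trifluoromethylsulfonyloxy)-3,4-dihydro-1H-isoquinoline-2-carboxylate | FC(F)(F)S(=O)(=O)Oc1ccc(OC)c2c1C[C@@H](C)N(C(=O)OC(C)(C)C)[C@@H]2C
F2 | step 18 | (1R,3R)-8-hydroxy-1,3-dimethyl-1,2,3,4-tetrahydroisoquinolin-5-yl trifluoromethanesulfonate | FC(F)(F)S(=O)(=O)Oc1ccc(O)c2c1C[C@@H](C)N[C@@H]2C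
F3 | step 18 | tert-butyl (1R,3R)-8-hydroxy-1,3-dimethyl-5-(trifluoromethylsulfonyloxy)-3,4-dihydro-1H-isoquinoline-2-carboxylate | FC(F)(F)S(=O)(=O)Oc1ccc(O)c2c1C[C@@H](C)N(C(=O)OC(C)(C)C)[C@@H]2C
F4 | step 18 | tert-butyl (1R,3R)-8-(methoxymethoxy)-1,3-dimethyl-5-(trifluoromethylsulfonyloxy)-3,4-dihydro-1H-isoquinoline-2-carboxylate | FC(F)(F)S(=O)(=O)Oc1ccc(OCOC)c2c1C[C@@H](C)N(C(=O)OC(C)(C)C)[C@@H]2C
F5 | step 18 | tert-butyl (1R,3R)-8-(methoxymethoxy)-1,3-dimethyl-5-(4,4,5,5-tetramethyl-1,3,2-dioxaborolan-2-yl)-3,4-dihydro-1H-isoquinoline-2-carboxylate | CC1(C)OB(OC1(C)C)c1ccc(OCOC)c2c1C[C@@H](C)N(C(=O)OC(C)(C)C)[C@@H]2C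
F6 | step 18 | bis(N-Boc) tetrakis(MOM) quateraryl | COc1cc(C)cc2c(-c3ccc(OCOC)c4c3C[C@@H](C)N(C(=O)OC(C)(C)C)[C@@H]4C)cc(-c3ccc4c(-c5ccc(OCOC)c6c5C[C@@H](C)N(C(=O)OC(C)(C)C)[C@@H]6C)c(C)cc(OC)c4c3OCOC)c(OCOC)c12
F7 | step 19 | bis(5-aryl-cyclohexa-2,5-diene-5,8-diol) from 31 (carbinol centres undefined) | COc1cc(C)cc2c(C3(O)C=CC(O)C4=C3C[C@@H](C)N(C(=O)OC(C)(C)C)[C@@H]4C)cc(-c3ccc4c(C5(O)C=CC(O)C6=C5C[C@@H](C)N(C(=O)OC(C)(C)C)[C@@H]6C)c(C)cc(OC)c4c3OCOC)c(OCOC)c12
F8 | step 8 | 8'-bromo binaphthol monoacetate | COc1cc(C)cc2c(Br)cc(-c3ccc4cc(C)cc(OC)c4c3OC(C)=O)c(O)c12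
F9 | step 8 | 8'-bromo 5'-MOM ether 5''-acetate | COc1cc(C)cc2c(Br)cc(-c3ccc4cc(C)cc(OC)c4c3OC(C)=O)c(OCOC)c12
F10 | step 8 | 8',1''-dibromo 5'-MOM ether 5''-acetate | COc1cc(C)cc2c(Br)cc(-c3ccc4c(Br)c(C)cc(OC)c4c3OC(C)=O)c(OCOC)c12
F11 | step 8 | 8',1''-dibromo 5'-MOM ether 5''-naphthol | COc1cc(C)cc2c(Br)cc(-c3ccc4c(Br)c(C)cc(OC)c4c3O)c(OCOC)c12
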